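**A direct plan and its weak points**

A direct plan would make the cyclohexene first, by a catalytic enantioselective Diels–Alder reaction of silyloxydiene A1 with enal A2, and would carry the adduct to the cyclohexadiene acid A3.
It would then add the C5 quaternary centre through a tethered second Diels–Alder reaction to the bridged lactone A4 and a retro-aldol opening to aldehyde A5, and would close the cyclopentanone last by Dieckmann condensation.
- The tethered cycloaddition to A4 would be weak: it would need about 160 °C on a diene prone to 1,5-shifts, would run against the electronic bias of the diene, and would build a lactone and two stereocentres only to destroy them, at about five steps for one C–C bond.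
- The first Diels–Alder reaction would be weak: a trisubstituted α,β-dialkyl enal is a poor dienophile, it must form a quaternary centre next to the ethyl-bearing diene terminus, and the centre set by the endo approach would be erased at once with stoichiometric Pd(OAc)2.
- The cyclopentanone end game would be weak: C1 and C3 would be left to base equilibration after the Dieckmann closure, and the finished skeleton would see chloride at 150 °C and iodide at 115 °C to free one hindered acid.

**Retrosynthetic overview**

Target numbering (hexahydroindene): C1 and C3 are the CHMe carbons flanking the C2 ketone, C3a and C7a the ring fusion, C4 = C(Et)CO2H, C5 = C(Et)(styryl), C6=C7(Me) the ring alkene.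
The cyclohexene C3a–C4–C5–C6=C7–C7a is a Diels–Alder retron whose diene and dienophile are already linked through C1–C2–C3. Cutting C4–C5 and C3a–C7a together therefore opens both rings at once to the linear all-E tetraenal 19.
Only C1 and C3 (both R) are brought to that step. Each is allylic to one reacting terminus and faces a cis alkyl group (C7–Me, C4–Et), so 1,3-allylic strain should relay them to C3a, C4, C5 and C7a as a group.
19 forms in the flask by Wittig olefination of aldehyde 17. 17 comes from alkyne 9 and dienyl iodide 13 (union at C6–C7), and 9 from a propargylation that sets C1/C2 on the Roche-derived aldehyde 3 (C3).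
No quaternary centre is made on a preformed ring, no ring stereocentre is made and erased, C1/C3 are never left to equilibration, and the end game is three mild steps at or below 23 °C.

Key step: step 11

**Route**

Step 1
Reactants: 1 methyl (R)-3-hydroxy-2-methylpropanoate
Product: 2 methyl (R)-2-methyl-3-(triethylsilyloxy)propanoate
Conditions: Et3SiCl (1.1 equiv), imidazole (1.5 equiv), CH2Cl2, 0 to 23 °C
Reagents that add atoms: chlorotriethylsilane, CC[Si](Cl)(CC)CC
Why: Silyl ether formation at the primary alcohol leaves the stereocentre (the future C3) untouched, and a primary triethylsilyl ether is chosen because step 10 can oxidise it directly to the aldehyde.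

Step 2
Reactants: 2 methyl (R)-2-methyl-3-(triethylsilyloxy)propanoate
Product: 3 (R)-2-methyl-3-(triethylsilyloxy)propanal
Conditions: i-Bu2AlH (1.1 equiv), CH2Cl2, −78 °C; MeOH, then aq. potassium sodium tartrate; used crude
Reagents that add atoms: none
Why: Partial ester reduction with i-Bu2AlH should stop at the tetrahedral aluminium hemiacetal at −78 °C and release the aldehyde on work-up, and the α-stereocentre is not touched if the aldehyde is used at once.

Step 3
Reactants: 4 pent-3-yn-2-one
Product: 5 (S)-pent-3-yn-2-ol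
Conditions: RuCl[(S,S)-TsDPEN](p-cymene) (0.5 mol %), i-PrOH, 23 °C
Reagents that add atoms: none
Why: Noyori asymmetric transfer hydrogenation of an alkynyl ketone, in which the (S,S) catalyst delivers hydride to the face that gives the (S) carbinol, the alkyne taking the place an aryl group takes in aryl ketones.

Step 4
Reactants: 5 (S)-pent-3-yn-2-ol
Product: 6 (S)-pent-3-yn-2-yl methanesulfonate
Conditions: MsCl (1.2 equiv), Et3N (1.5 equiv), CH2Cl2, −78 to 0 °C
Reagents that add atoms: methanesulfonyl chloride, CS(=O)(=O)Cl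
Why: O-Sulfonylation with retention at carbon gives the propargylic mesylate needed for step 5, used without chromatography.

Step 5
Reactants: 3 (R)-2-methyl-3-(triethylsilyloxy)propanal; 6 (S)-pent-3-yn-2-yl methanesulfonate (1.3 equiv)
Product: 8 (2R,3R,4R)-2,4-dimethyl-1-(triethylsilyloxy)hept-5-yn-3-ol, via allenylzinc 7 (not isolated)
Conditions: Pd(OAc)2 (5 mol %), PPh3 (5 mol %), Et2Zn (3 equiv), THF, −78 to −20 °C; aq. NH4Cl
Reagents that add atoms: none
Why: Marshall propargylation, in which zerovalent palladium opens the mesylate by anti SN2′ attack, transmetalation gives the (M)-allenylzinc 7, and its cyclic SE2′ addition to the aldehyde gives the anti homopropargylic alcohol, so the reagent sets the future C1 (R, net inversion at the mesylate carbon) and the carbinol, while the Felkin preference of the α-methyl aldehyde is matched (anti,syn triad).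

Step 6
Reactants: 8 (2R,3R,4R)-2,4-dimethyl-1-(triethylsilyloxy)hept-5-yn-3-ol
Product: 9 (4R,5R,6R)-4,6-dimethyl-5,7-bis(triethylsilyloxy)hept-2-yne
Conditions: Et3SiOTf (1.2 equiv), 2,6-lutidine (2 equiv), CH2Cl2, −78 to 0 °C
Reagents that add atoms: triethylsilyl trifluoromethanesulfonate, CC[Si](CC)(CC)OS(=O)(=O)C(F)(F)F
Why: Silyl ether formation with the silyl triflate covers the hindered secondary alcohol, so that the hydrozirconation of step 9 is governed by sterics and not by a zirconium alkoxide.

Step 7
Reactants: 10 (E)-cinnamaldehyde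
Product: 11 [(E)-but-1-en-3-yn-1-yl]benzene
Conditions: Me3SiCHN2 (1.2 equiv), n-BuLi (1.2 equiv), THF, −78 to 0 °C
Reagents that add atoms: (trimethylsilyl)diazomethane, C[Si](C)(C)C=[N+]=[N-]
Why: Colvin rearrangement (1,2-addition of the lithiated diazomethane, Peterson-type elimination, loss of N2 and 1,2-hydrogen shift in the alkylidene carbene) should give the terminal enyne with the E alkene intact, under aprotic conditions that avoid conjugate addition to the enal.

Step 8
Reactants: 11 [(E)-but-1-en-3-yn-1-yl]benzene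
Product: 13 [(1E,3E)-3-ethyl-4-iodobuta-1,3-dien-1-yl]benzene, via dienylcopper 12 (not isolated)
Conditions: EtMgBr (1.2 equiv), CuBr·SMe2 (1.2 equiv), Et2O/Me2S, −45 °C; 11, −45 to −25 °C; then I2 (1.3 equiv), THF, −78 to 0 °C
Reagents that add atoms: ethylmagnesium bromide, CC[Mg]Br; iodine, II
Why: Normant carbocupration adds ethylcopper syn across the terminal alkyne with ethyl on the internal carbon, and iodinolysis of the dienylcopper with retention should give the iodide with ethyl cis and styryl trans to iodine, the geometry the diene of step 11 needs.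

Step 9
Reactants: 9 (4R,5R,6R)-4,6-dimethyl-5,7-bis(triethylsilyloxy)hept-2-yne; 13 [(1E,3E)-3-ethyl-4-iodobuta-1,3-dien-1-yl]benzene (1.2 equiv)
Product: 16 [(1E,3E,5E,7R,8R,9R)-3-ethyl-5,7,9-trimethyl-8,10-bis(triethylsilyloxy)deca-1,3,5-trien-1-yl]benzene, via alkenylzirconocene chloride 14 (not isolated), via alkenylzinc chloride 15 (not isolated)
Conditions: Cp2Zr(H)Cl (1.6 equiv), THF, 50 °C; ZnCl2 (1.6 equiv), 0 °C; 13, Pd(PPh3)4 (5 mol %), THF, 23 °C
Reagents that add atoms: none
Why: Hydrozirconation followed by Negishi coupling, in which syn addition of Zr–H under equilibrating conditions puts zirconium on the methyl-bearing (less hindered) alkyne carbon and zinc-assisted cross-coupling at zerovalent palladium joins C6 and C7 with retention on both partners, so the triene should be all-E.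

Step 10
Reactants: 16 [(1E,3E,5E,7R,8R,9R)-3-ethyl-5,7,9-trimethyl-8,10-bis(triethylsilyloxy)deca-1,3,5-trien-1-yl]benzene
Product: 17 (2S,3R,4R,5E,7E,9E)-8-ethyl-2,4,6-trimethyl-10-phenyl-3-(triethylsilyloxy)deca-5,7,9-trienal
Conditions: (COCl)2 (4 equiv), DMSO (8 equiv), CH2Cl2, −78 to −40 °C; Et3N (12 equiv), −78 to 0 °C
Reagents that add atoms: none
Why: Swern oxidation of a primary triethylsilyl ether, in which the chlorosulfonium reagent cleaves the unhindered primary silyl ether and oxidises it to the aldehyde in one operation while the hindered secondary silyl ether stays (the descriptor at C2 of 17 changes from R to S only because the CIP priorities change).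

Step 11
Reactants: 17 (2S,3R,4R,5E,7E,9E)-8-ethyl-2,4,6-trimethyl-10-phenyl-3-(triethylsilyloxy)deca-5,7,9-trienal; 18 2-(triphenylphosphoranylidene)butanal (1.5 equiv)
Product: 20 (1R,2R,3R,3aS,4S,5R,7aS)-4,5-diethyl-1,3,7-trimethyl-5-[(E)-2-phenylethenyl]-2-(triethylsilyloxy)-2,3,3a,4,5,7a-hexahydro-1H-indene-4-carbaldehyde, via tetraenal 19 (not isolated)
Conditions: BHT (5 mol %), PhMe (0.05 M), 85 °C; then 110 °C if 19 persists, Ar
Reagents that add atoms: none
Why: The stabilised ylide 18 turns the aldehyde into the (E)-2-ethylenal 19 (Wittig olefination), which at the same temperature should undergo a concerted, asynchronous, suprafacial [4+2] cycloaddition between the all-E diene C5=C6–C7=C7a and the enal C3a=C4 (thermal intramolecular Diels–Alder reaction). The closest known reaction type is the tandem Wittig/intramolecular Diels–Alder cyclisation of 1,6,8-nonatrienes with a terminal acceptor to trans-hydrindenes. The cyclopentane closes in the fused mode over the three-atom tether C1–C2–C3 as the leading C3a–C7a bond forms at the enal β-carbon, and the cyclohexene closes as the new six-membered ring when the lagging C4–C5 bond joins the two fully substituted carbons. C7a and C5 are set by the diene face, which C1 selects through 1,3-allylic strain with the C7 methyl (C1–H eclipses the alkene, the tether leaves from one face), with styryl outside and ethyl inside because of the E geometry; C3a and C4 are set by the enal face, which C3 selects in the same way against the C4 ethyl, with formyl cis to styryl because of the E enal. Since C1 and C3 have the same sense, both strain minima are met only in the trans-fused transition state with formyl endo, so substrate control is matched at both ends and the C2 silyloxy group is a bystander. The step needs π-facial and endo/exo selectivity (regiochemistry is fixed by the tether), and the product aldehyde on a quaternary carbon is inert to excess ylide.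

Step 12
Reactants: 20 (1R,2R,3R,3aS,4S,5R,7aS)-4,5-diethyl-1,3,7-trimethyl-5-[(E)-2-phenylethenyl]-2-(triethylsilyloxy)-2,3,3a,4,5,7a-hexahydro-1H-indene-4-carbaldehyde
Product: 21 (1R,2R,3R,3aS,4S,5R,7aS)-4,5-diethyl-1,3,7-trimethyl-5-[(E)-2-phenylethenyl]-2-(triethylsilyloxy)-2,3,3a,4,5,7a-hexahydro-1H-indene-4-carboxylic acid
Conditions: NaClO2 (5 equiv), NaH2PO4 (5 equiv), 2-methyl-2-butene (30 equiv), t-BuOH/H2O, 0 to 23 °C
Reagents that add atoms: sodium chlorite, [Na+].[O-]Cl=O
Why: Pinnick oxidation converts the non-enolisable neopentyl aldehyde into the acid while 2-methyl-2-butene traps hypochlorous acid before it reaches the styryl and ring alkenes, and it is run before desilylation so that a hydroxy aldehyde, which could close to a bridged lactol, never forms.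

Step 13
Reactants: 21 (1R,2R,3R,3aS,4S,5R,7aS)-4,5-diethyl-1,3,7-trimethyl-5-[(E)-2-phenylethenyl]-2-(triethylsilyloxy)-2,3,3a,4,5,7a-hexahydro-1H-indene-4-carboxylic acid
Product: 22 (1R,2R,3R,3aS,4S,5R,7aS)-4,5-diethyl-2-hydroxy-1,3,7-trimethyl-5-[(E)-2-phenylethenyl]-2,3,3a,4,5,7a-hexahydro-1H-indene-4-carboxylic acid
Conditions: Bu4NF (3 equiv), THF, 23 °C; pH 4 buffer
Reagents that add atoms: none
Why: Fluoride-induced desilylation frees the C2 alcohol, and under these basic conditions the carboxylate cannot lactonise onto it.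

Step 14
Reactants: 22 (1R,2R,3R,3aS,4S,5R,7aS)-4,5-diethyl-2-hydroxy-1,3,7-trimethyl-5-[(E)-2-phenylethenyl]-2,3,3a,4,5,7a-hexahydro-1H-indene-4-carboxylic acid
Product: 23 dinorspiculoic acid A, (1R,3R,3aS,4S,5R,7aS)-4,5-diethyl-1,3,7-trimethyl-2-oxo-5-[(E)-2-phenylethenyl]-2,3,3a,4,5,7a-hexahydro-1H-indene-4-carboxylic acid
Conditions: Dess–Martin periodinane (1.5 equiv), CH2Cl2, 0 to 23 °C; aq. Na2S2O3
Reagents that add atoms: none
Why: Dess–Martin oxidation of the secondary alcohol gives the C2 ketone under near-neutral conditions, and C1 and C3, which become enolisable only now, already hold the all-trans arrangement (each methyl trans to the neighbouring ring bond), so no equilibration is needed.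

**Compound list**

1 | methyl (R)-3-hydroxy-2-methylpropanoate | COC(=O)[C@H](C)CO | starting material
2 | methyl (R)-2-methyl-3-(triethylsilyloxy)propanoate | COC(=O)[C@H](C)CO[Si](CC)(CC)CC | intermediate
3 | (R)-2-methyl-3-(triethylsilyloxy)propanal | O=C[C@H](C)CO[Si](CC)(CC)CC | intermediate
4 | pent-3-yn-2-one | CC#CC(C)=O | starting material
5 | (S)-pent-3-yn-2-ol | CC#C[C@H](C)O | intermediate
6 | (S)-pent-3-yn-2-yl methanesulfonate | CC#C[C@H](C)OS(C)(=O)=O | intermediate
7 | ethyl[(M)-penta-2,3-dien-2-yl]zinc (allenylzinc, not isolated) | [H]C(C)=[C@@]=C(C)[Zn]CC | intermediate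
8 | (2R,3R,4R)-2,4-dimethyl-1-(triethylsilyloxy)hept-5-yn-3-ol | CC#C[C@@H](C)[C@@H](O)[C@H](C)CO[Si](CC)(CC)CC | intermediate
9 | (4R,5R,6R)-4,6-dimethyl-5,7-bis(triethylsilyloxy)hept-2-yne | CC#C[C@@H](C)[C@@H](O[Si](CC)(CC)CC)[C@H](C)CO[Si](CC)(CC)CC | intermediate
10 | (E)-cinnamaldehyde | O=C/C=C/c1ccccc1 | starting material
11 | [(E)-but-1-en-3-yn-1-yl]benzene | C#C/C=C/c1ccccc1 | intermediate
12 | [(1E,3E)-2-ethyl-4-phenylbuta-1,3-dien-1-yl]copper (as its MgBr2 complex, not isolated) | [Cu]/C=C(CC)/C=C/c1ccccc1 | intermediate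
13 | [(1E,3E)-3-ethyl-4-iodobuta-1,3-dien-1-yl]benzene | I/C=C(CC)/C=C/c1ccccc1 | intermediate
14 | chlorobis(cyclopentadienyl)[(2E,4R,5R,6R)-4,6-dimethyl-5,7-bis(triethylsilyloxy)hept-2-en-2-yl]zirconium (not isolated; rings drawn σ-bound) | CC[Si](CC)(CC)OC[C@@H](C)[C@H](O[Si](CC)(CC)CC)[C@H](C)/C=C(C)/[Zr](Cl)(C1C=CC=C1)C1C=CC=C1 | intermediate
15 | chloro[(2E,4R,5R,6R)-4,6-dimethyl-5,7-bis(triethylsilyloxy)hept-2-en-2-yl]zinc (not isolated) | CC[Si](CC)(CC)OC[C@@H](C)[C@H](O[Si](CC)(CC)CC)[C@H](C)/C=C(C)/[Zn]Cl | intermediate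
16 | [(1E,3E,5E,7R,8R,9R)-3-ethyl-5,7,9-trimethyl-8,10-bis(triethylsilyloxy)deca-1,3,5-trien-1-yl]benzene | CC[Si](CC)(CC)OC[C@@H](C)[C@H](O[Si](CC)(CC)CC)[C@H](C)/C=C(C)/C=C(CC)/C=C/c1ccccc1 | intermediate
17 | (2S,3R,4R,5E,7E,9E)-8-ethyl-2,4,6-trimethyl-10-phenyl-3-(triethylsilyloxy)deca-5,7,9-trienal | O=C[C@@H](C)[C@H](O[Si](CC)(CC)CC)[C@H](C)/C=C(C)/C=C(CC)/C=C/c1ccccc1 | intermediate
18 | 2-(triphenylphosphoranylidene)butanal | CCC(C=O)=P(c1ccccc1)(c1ccccc1)c1ccccc1 | starting material
19 | (2E,4R,5R,6R,7E,9E,11E)-2,10-diethyl-4,6,8-trimethyl-12-phenyl-5-(triethylsilyloxy)dodeca-2,7,9,11-tetraenal (not isolated) | O=C/C(CC)=C/[C@@H](C)[C@H](O[Si](CC)(CC)CC)[C@H](C)/C=C(C)/C=C(CC)/C=C/c1ccccc1 | intermediate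
20 | (1R,2R,3R,3aS,4S,5R,7aS)-4,5-diethyl-1,3,7-trimethyl-5-[(E)-2-phenylethenyl]-2-(triethylsilyloxy)-2,3,3a,4,5,7a-hexahydro-1H-indene-4-carbaldehyde | CC[C@@]1(/C=C/c2ccccc2)C=C(C)[C@H]2[C@@H]([C@@H](C)[C@H](O[Si](CC)(CC)CC)[C@@H]2C)[C@]1(CC)C=O | intermediate
21 | (1R,2R,3R,3aS,4S,5R,7aS)-4,5-diethyl-1,3,7-trimethyl-5-[(E)-2-phenylethenyl]-2-(triethylsilyloxy)-2,3,3a,4,5,7a-hexahydro-1H-indene-4-carboxylic acid | CC[C@@]1(/C=C/c2ccccc2)C=C(C)[C@H]2[C@@H]([C@@H](C)[C@H](O[Si](CC)(CC)CC)[C@@H]2C)[C@]1(CC)C(=O)O | intermediate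
22 | (1R,2R,3R,3aS,4S,5R,7aS)-4,5-diethyl-2-hydroxy-1,3,7-trimethyl-5-[(E)-2-phenylethenyl]-2,3,3a,4,5,7a-hexahydro-1H-indene-4-carboxylic acid | CC[C@@]1(/C=C/c2ccccc2)C=C(C)[C@H]2[C@@H]([C@@H](C)[C@H](O)[C@@H]2C)[C@]1(CC)C(=O)O | intermediate
23 | dinorspiculoic acid A | CC[C@@]1(/C=C/c2ccccc2)C=C(C)[C@H]2[C@@H]([C@@H](C)C(=O)[C@@H]2C)[C@]1(CC)C(=O)O | target

**Step count and risks**

Total step count: 14. Longest linear sequence: 10 steps (steps 1, 2, 5, 6, 9, 10, 11, 12, 13, 14).

Steps most likely to fail:

1. Step 11. The olefination of the α-branched aldehyde may be slow at the temperature it needs, so that epimerisation at the α-carbon or β-elimination of silanol competes before the cycloaddition. The fallback would set out from 17 and make the enal at room temperature by oxidation instead of by a hot Wittig reaction. Ethyl 2-(triphenylphosphoranylidene)butanoate in CH2Cl2 at 40 °C should give ethyl (2E,4R,5R,6R,7E,9E,11E)-2,10-diethyl-4,6,8-trimethyl-12-phenyl-5-(triethylsilyloxy)dodeca-2,7,9,11-tetraenoate F1. i-Bu2AlH at −78 °C should then give (2E,4R,5R,6R,7E,9E,11E)-2,10-diethyl-4,6,8-trimethyl-12-phenyl-5-(triethylsilyloxy)dodeca-2,7,9,11-tetraen-1-ol F2. MnO2 in CH2Cl2 at 23 °C should give the enal 19, which would cyclise at 23 to 60 °C, and the route is rejoined at 20.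

2. Step 9. Regiocontrol in the hydrozirconation may be incomplete (zirconium next to the branched carbon), or excess hydride may reduce the iodide partner. The fallback would set out from 9 and reverse the polarity of the union with an isolated, purified electrophile. Cp2Zr(H)Cl followed by I2 should give (2E,4R,5R,6R)-2-iodo-4,6-dimethyl-5,7-bis(triethylsilyloxy)hept-2-ene F3, separable from its regioisomer. Iodine–lithium exchange on 13 (t-BuLi, Et2O, −78 °C) and Bu3SnCl should give tributyl[(1E,3E)-2-ethyl-4-phenylbuta-1,3-dien-1-yl]stannane F4. Stille coupling of the two (Pd2(dba)3, AsPh3, CuI, NMP, 40 °C) would rejoin the route at 16.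

3. Step 8. The carbocupration of a conjugated enyne may lose regiochemistry (copper on the internal carbon, or 1,4-addition to an allene). The fallback would set out from 11 and deliver the ethyl group as an electrophile. Borylcupration with B2pin2 (CuCl 10 mol %, Xantphos, NaOt-Bu, THF, 23 °C), which puts boron on the terminal carbon, and trapping of the alkenylcopper with EtI should give 2-[(1E,3E)-2-ethyl-4-phenylbuta-1,3-dien-1-yl]-4,4,5,5-tetramethyl-1,3,2-dioxaborolane F5. Stereoretentive iododeboronation (NaOMe, then ICl, THF, −78 °C) would rejoin the route at 13.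

**Further compounds**

F1 | step 11 | ethyl (2E,4R,5R,6R,7E,9E,11E)-2,10-diethyl-4,6,8-trimethyl-12-phenyl-5-(triethylsilyloxy)dodeca-2,7,9,11-tetraenoate | CCOC(=O)/C(CC)=C/[C@@H](C)[C@H](O[Si](CC)(CC)CC)[C@H](C)/C=C(C)/C=C(CC)/C=C/c1ccccc1
F2 | step 11 | (2E,4R,5R,6R,7E,9E,11E)-2,10-diethyl-4,6,8-trimethyl-12-phenyl-5-(triethylsilyloxy)dodeca-2,7,9,11-tetraen-1-ol | OC/C(CC)=C/[C@@H](C)[C@H](O[Si](CC)(CC)CC)[C@H](C)/C=C(C)/C=C(CC)/C=C/c1ccccc1
F3 | step 9 | (2E,4R,5R,6R)-2-iodo-4,6-dimethyl-5,7-bis(triethylsilyloxy)hept-2-ene | CC[Si](CC)(CC)OC[C@@H](C)[C@H](O[Si](CC)(CC)CC)[C@H](C)/C=C(C)/I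
F4 | step 9 | tributyl[(1E,3E)-2-ethyl-4-phenylbuta-1,3-dien-1-yl]stannane | CCCC[Sn](CCCC)(CCCC)/C=C(CC)/C=C/c1ccccc1
F5 | step 8 | 2-[(1E,3E)-2-ethyl-4-phenylbuta-1,3-dien-1-yl]-4,4,5,5-tetramethyl-1,3,2-dioxaborolane | B1(/C=C(CC)/C=C/c2ccccc2)OC(C)(C)C(C)(C)O1
A1 | direct plan | (E)-2-(triisopropylsilyloxy)hexa-1,3-diene | C=C(O[Si](C(C)C)(C(C)C)C(C)C)/C=C/CC
A2 | direct plan | methyl (E)-4-formylhex-3-enoate | O=C/C(CC)=C/CC(=O)OC
A3 | direct plan | 1,6β-diethyl-5β-(2-methoxy-2-oxoethyl)-3-methylcyclohexa-1,3-diene-6α-carboxylic acid | CC[C@@]1(C(=O)O)C(CC)=CC(C)=C[C@H]1CC(=O)OC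
A4 | direct plan | tricyclic γ-lactone of the tethered cycloaddition (bicyclo[2.2.2]octene bridged by the lactone, ethyl ester on the two-carbon bridge) | CC[C@@]12C(=O)O[C@H]3[C@]1(CC)C=C(C)[C@H]([C@]3(C)C(=O)OCC)[C@H]2CC(=O)OC
A5 | direct plan | cyclohexene aldehyde triester of the retro-aldol opening | CC[C@@]1(C(=O)OC)[C@](CC)(C=O)C=C(C)[C@H]([C@@H](C)C(=O)OC)[C@H]1CC(=O)OC
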